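Side product keeps time. In the west run, first and second end groups have already made 91.8% links at 0.333 min; after that, free first end groups attack links, slowly.

| flask | first end groups | second end groups | remark | time |
|---|---|---|---|---|
| west | 0.13 M | 0.95 equiv | run made earlier |  |
| south-east | 0.13 M | 0.47 equiv | run made earlier |  |
| north-west | 0.13 M | 1.9 equiv | run made earlier |  |
| violet | 0.13 M | 0.950 equiv (fed, over 3.0 min) | all else is in the flask from the start; the feed brings no volume worth counting | 5.0 min |
| grey | 0.13 M (fed, over 3.0 min) | 0.950 equiv | all else is in the flask from the start; the feed brings no volume worth counting | 5.0 min |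
| green | 0.13 M | 0.950 equiv | everything together at the start | 5.0 min |
| amber | 0.13 M | 0.950 equiv (in portions, 3, over 3.0 min) | first portion at the start, last at 3.0 min | 5.0 min |

| run | time / min | side product / % | links / % |
|---|---|---|---|
| west | 0.333 | 1.1 | 91.8 |
| west | 1.00 | 0.9 | 94.0 |
| west | 2.00 | 0.1 | 95.3 |
| west | 2.50 | 0.6 | 95.4 |
| west | 4.00 | 1.6 | 94.9 |
| west | 5.00 | 0.1 | 94.9 |
| south-east | 0.200 | 1.0 | 47.2 |
| south-east | 0.667 | 1.9 | 45.6 |
| south-east | 1.00 | 5.4 | 45.3 |
| south-east | 1.50 | 6.7 | 43.5 |
| south-east | 2.50 | 11.7 | 41.3 |
| south-east | 3.00 | 14.1 | 39.1 |
| north-west | 0.500 | 1.3 | 100.0 |
| north-west | 1.00 | 1.1 | 100.5 |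
| north-west | 1.50 | 0 | 97.6 |
| north-west | 2.00 | 0.8 | 99.5 |
| north-west | 2.50 | 2.2 | 98.6 |
| north-west | 3.00 | 0 | 99.5 |

(each reading ± 1 percentage point)

- the flask that comes out highest in amount of side product, in percent of the first end groups charged, or "all alike" when all lie within 1.5 percentage points (violet / grey / green / amber / all alike)
- side product at the end, in percent of the first end groups charged, violet
- side product at the end, in percent of the first end groups charged, grey
- side product at the end, in percent of the first end groups charged, green
- side product at the end, in percent of the first end groups charged, amber

- percent here means first end groups units held: one side product counts as two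
- what is said of links includes crystals
- crystals is a solid; its amount is given per volume of the solution
- steps that have been proposed: crystals <-> links; first end groups + links -> side product; first end groups + second end groups -> links + released group

Freeze c(links). In the south-east run, links stay between 39.1% and 47.2% while side product climbs at 0.0468 min⁻¹, with a free fraction of first end groups averaging 49.3%. Their ratio is the burn constant 0.0949 min⁻¹, side product gained per minute per unit free fraction at that c(links), a pseudo-first-order constant. Scaled to the links of the west run, it would give 4.77% by 5.00 min, yet the readings there are 1.6% and 0.1%. So this text's own reckoning takes the solid to cap dissolved links near 47.2%.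

Then each setting is an area under the free fraction. Charging together (green) is reckoned at 5.00% free for the whole time, giving 2.37%. For feeding first end groups (grey), this reckoning counts free first end groups from 2.85 min, when the feed has matched the second end groups charged, and sets aside any that stand free earlier, giving 1.02%. Feeding second end groups (violet) brings links to the cap at 1.49 min, and the area up to the end of the feed gives 8.99%. Equally spaced portions (amber) are reckoned with the free fraction at 68.3%, then 36.7%, giving 11.7%, the highest of these.

The forecast, holding that “dissolved links look capped by crystals”, names amber: violet 11.5%, grey 1.2%, green 2.3%, amber 13%. Its violet stands above this reckoning.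

The flasks give amber as highest: violet 9.49%, grey 1.71%, green 2.81%, amber 12.0%.

    crystals ⇌ links, rate k1*(cs1 - [links]) while solid is left; crystals form when [links] > cs1 (solubility = 0.0620 M, k = 18.0 min⁻¹)
    first end groups + links → side product (k = 0.810 L mol⁻¹ min⁻¹)
    first end groups + second end groups → links + released group (k = 330 L mol⁻¹ min⁻¹)

At 2.50 min, amber holds 31.8% first end groups beside 58.5% links, crystals of 10.9% counted in them. The burn constant gives amber 1.5 percentage points up to 3.00 min, where side product goes from 9.70% to 11.3%. For green, from 2.50 min to 5.00 min, it gives 0.91 points, and side product goes from 1.85% to 2.81%.

Readings and results were generated by integration with made-up constants; the scatter is artificial.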